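**The problem**

The target is a heliangolide: a cyclodecane with a trans-fused α-methylene-γ-butyrolactone across C6–C7, a (4Z)-trisubstituted alkene, a trans 1,10-epoxide, a free allylic hydroxyl at C3 and a (2R,3R)-2,3-epoxy-2-methylbutanoate on the C8 oxygen (germacrane numbering throughout). C6, C7 and C8 form a contiguous triad (6R,7R,8R) in which C11 is trans to the lactone oxygen on C6 but cis to the acyloxy group on C8. C3 (S) is separated from that triad by the C4=C5 alkene and cannot be induced from it. C1 and C10 arise together when the E-alkene is epoxidised and can only be governed by the ring conformation, and the two centres of the side-chain acid are best set by a reagent-controlled epoxidation. Three features forbid rough treatment: the methylene lactone (Michael acceptor), the 1,10-epoxide (acid opens it across the ring onto C4=C5) and the 1,5-diene, which can drain by Cope rearrangement on heating. The enabling feature is that C10=C1–C2–C3–C4=C5 is a 1,5-diene with the C6 oxygen next to C5. Joining C1 to C4 and C5 to C10 on paper folds the ring into a bicyclo[2.2.0]hexane fused to a cyclohexanone, the photoadduct of a 3-methylcyclohex-2-enone (C5–C10) and a 1-methylcyclobutene (C1–C4), with C8 carried by the enone and C3 by the cyclobutene. The one snag is C7: enolate alkylation beside an oxygen-bearing carbon is reliably anti, whereas the target is 7,8-cis. C8 is therefore carried as its epimer and inverted in the esterification.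

**Retrosynthesis**

Target 34 is traced to silyl ether 33 and then to diene ester 32 by removing the C1–O and C10–O bonds. Epoxidation is placed last but one because the epoxide is the most acid-sensitive group. With C3 still silylated, the isolated C1=C10 alkene is the only electron-rich, unshielded alkene left. The forward step must be selective for position and face.

Ester 32 is cut at the C8–O bond into alcohol 27 (8S) and epoxy acid 31. A simple acylation with retention would demand a 7,8-cis alcohol, which no enolate alkylation next to C8 delivers. A Mitsunobu esterification attaches the side chain and inverts C8 in one operation. The acid 31 carries its two stereocentres independently.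

Alcohol 27 comes from methylene lactone 26 and this from lactone 23 (C11=C13 removed). 23 is opened at the C12–O bond and the C6 carbinol taken back to the ketone, giving cyclodecadienone 21. The forward reduction must give the 6R alcohol, trans to C11. The C8 ether, 1,3 to the carbonyl, offers a chelate for this.

Dienone 21 is the retron for the key sequence. Re-forming the C1–C4 and C5–C10 σ-bonds turns the C1=C10 and C4=C5 alkenes into the central cyclobutane of tricyclic ketone 20. This removes any end-to-end closure of the ten-membered ring. The forward thermolysis must give E at C1=C10 and Z at C4=C5.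

Tricycle 20 is cut at C1–C10 and C4–C5 into enone 10 and cyclobutene 18, the [2+2] photocycloaddition. Compared with a cut that closes the ring at C3–C4 or C2–C3, this one removes a ring, two skeletal bonds and all medium-ring entropy at once. It asks only for head-to-head regiochemistry and a cis ring fusion.

Enone 10 is cut at C7–C11 into enone 8 and methyl bromoacetate 9. The side chain is put on before the cycloaddition because a simple cyclohexenone enolate is alkylated anti to the neighbouring ether with certainty. The same relation would be a matter of conformation in the ten-membered ring.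

Enone 8 goes back through carbinol 7, enone 6, monoacetate 4 and meso ether 3 to cis,cis-cyclohexane-1,3,5-triol 1 and 4-methoxybenzyl chloride 2. The three carbinol carbons of 1 become C6, C8 and C10, and an enzyme decides the configuration of C8.

Cyclobutene 18 goes back through alcohol 17, cyclobutenone 16, 2-methylcyclobutanone 14 and hydrazone 12 to cyclobutanone 11. C3 is set by a catalytic asymmetric reduction.

Acid 31 goes back through epoxy alcohol 30 and (Z)-allylic alcohol 29 to methyl angelate 28. The Z geometry fixes the cis relation of carboxyl and C3′-methyl, and the tartrate fixes the absolute sense.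

**Roads not taken**

Alternative 1: The ring is cut at C3–C4. In the forward sense CrCl2 with catalytic NiCl2 turns a preset (Z)-alkenyl iodide at C4 into an alkenylchromium that adds to a C3 aldehyde, closing the ring and giving the hydroxy lactone A1.
- Merits: both alkene geometries are fixed before ring closure, no hot step is needed, the C3 carbinol is formed directly, and the lactone with its methylene group can be carried through the mild coupling.
- Weak points: C3 is created in the cyclisation with no neighbouring stereocentre to guide it, so its configuration rests on the closing conformation. The β,γ-unsaturated aldehyde is prone to enolisation and conjugation. High dilution and a large excess of chromium salt are needed. The whole C6–C8 triad must first be built on an open chain.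
- Comparison: this road is better where the chosen plan is weakest, since alkene geometry is secure and there is no Cope risk. Against that, the chosen plan sets C3 in a five-carbon building block under catalyst control and makes the ten-membered ring without any macrocyclisation.

Alternative 2: The lactone is cut at C7–C11. The anion of a malonate esterified to the C6 oxygen attacks C7 of a trans C7–C8 epoxide in a 5-exo closure, forming C7–C11 and the lactone ring and releasing the C8 hydroxyl, to give A2.
- Merits: the opening is stereospecific, so C7 is fixed relative to both C6 and C8 in one step, and the 7,8-cis relation appears directly with a free C8 hydroxyl ready for acylation with retention. On this point it is better than the chosen plan, which needs the C8 inversion of step 20.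
- Weak points: it solves only the triad. The ring must still be closed later, with the same uncertainty at C3 as in Alternative 1. Attack at C8 (6-endo) and base-induced elimination at the allylic C6 ester can compete. The extra allyl ester must be removed before methylenation.
- Comparison: the chosen plan accepts one inversion step in exchange for a ring construction that needs no acyclic stereotriad synthesis and no late cyclisation.

Alternative 3: The lactone is cut at C11–C12 and C12–O. [(salph)Al(THF)2][Co(CO)4] under CO would insert carbon monoxide into the primary C11–O bond of a trans-fused oxetane, giving lactone A3.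
- Merits: the C6–C7 relation is stored in the oxetane and passed on untouched at C6. No enolate is generated next to the C8 oxygen. The step is atom-economic and could be run late.
- Weak points: oxetanes are carbonylated far less readily than epoxides. The Lewis-acidic aluminium centre can ionise the allylic C6–O bond instead of letting the cobaltate attack C11. The oxetane itself presupposes a 7-hydroxymethyl-6-ol of the right configuration on a finished ten-membered ring, so neither the ring nor C7 is solved. A3 still lacks C13.
- Comparison: as a lactone tactic it is as good as the alkylation–reduction–lactonisation used here in stereochemical terms and gentler in base strength. The chosen plan sets against it that each of its lactone-forming steps is routine and that the ring synthesis comes with it.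

Key step: step 12

Assumption: the lipase acetylates the hydroxyl that leads to monoacetate 4 as drawn; if a given enzyme prefers the other one, the same compound is reached by its hydrolysis of the diacetate of 3.
Remark: germacrane numbering (C1–C15) is used for all carbocyclic intermediates, also before the ten-membered ring exists.

Step 1
Reactants: 1 cis,cis-cyclohexane-1,3,5-triol; 2 4-methoxybenzyl chloride
Product: 3 all-cis-5-(4-methoxybenzyloxy)cyclohexane-1,3-diol (meso)
Conditions: NaH (1.0 equiv), DMF, 0 °C to rt
Reagents that add atoms: none
Why: Williamson etherification of one of three equivalent hydroxyls; with one equivalent of alkoxide the mono-ether should predominate and is separable from triol and bis-ether; no stereocentre is touched.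

Step 2
Reactants: 3 all-cis-5-(4-methoxybenzyloxy)cyclohexane-1,3-diol
Product: 4 (1R,3R,5S)-3-hydroxy-5-(4-methoxybenzyloxy)cyclohexyl acetate
Conditions: Burkholderia cepacia lipase, vinyl acetate, t-BuOMe, 30 °C
Reagents that add atoms: vinyl acetate, C=COC(C)=O
Why: Enzymatic desymmetrisation by irreversible transesterification distinguishes the enantiotopic hydroxyls of the meso diol; this choice fixes the configuration of C8, since the acetylated carbon later loses its oxygen and the free carbinol becomes C10.

Step 3
Reactants: 4 (1R,3R,5S)-3-hydroxy-5-(4-methoxybenzyloxy)cyclohexyl acetate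
Product: 6 (R)-5-(4-methoxybenzyloxy)cyclohex-2-en-1-one, via acetoxy ketone 5 (not isolated)
Conditions: Dess–Martin periodinane, NaHCO3, CH2Cl2, 0 °C; then Et3N, 0 °C to rt
Reagents that add atoms: none
Why: Dess–Martin oxidation gives the β-acetoxy ketone, and triethylamine then triggers E1cB loss of acetate, a far better leaving group than the benzylic alkoxide, so the enone forms without touching C8.

Step 4
Reactants: 6 (R)-5-(4-methoxybenzyloxy)cyclohex-2-en-1-one
Product: 7 (5R)-1-methyl-5-(4-methoxybenzyloxy)cyclohex-2-en-1-ol (both C1 epimers)
Conditions: MeLi, Et2O, −78 °C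
Reagents that add atoms: methyllithium, [Li]C
Why: 1,2-Addition of an organolithium to the enone carbonyl at low temperature; the new carbinol centre is irrelevant because it becomes trigonal in step 5.

Step 5
Reactants: 7 (5R)-1-methyl-5-(4-methoxybenzyloxy)cyclohex-2-en-1-ol
Product: 8 (S)-3-methyl-5-(4-methoxybenzyloxy)cyclohex-2-en-1-one
Conditions: [C5H5NH][CrO3Cl] (pyridinium chlorochromate), 4 Å MS, CH2Cl2, rt
Reagents that add atoms: none
Why: Babler–Dauben oxidative transposition: the chromate ester of the tertiary allylic alcohol undergoes a [3,3] shift and oxidation, moving the oxygen to C6 and leaving the methyl on C10; C8 is untouched and its descriptor changes from R to S only because the carbonyl has changed sides.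

Step 6
Reactants: 8 (S)-3-methyl-5-(4-methoxybenzyloxy)cyclohex-2-en-1-one; 9 methyl bromoacetate
Product: 10 methyl 2-[(1R,6S)-6-(4-methoxybenzyloxy)-4-methyl-2-oxocyclohex-3-en-1-yl]acetate
Conditions: LiN(iPr)2, THF, −78 °C; 9, DMPU, −78 to −40 °C; cold AcOH quench
Reagents that add atoms: none
Why: Kinetic α′-deprotonation gives the cross-conjugated lithium dienolate, which is alkylated at C7 anti to the adjacent C8 ether (7R, trans, also the thermodynamic epimer); at −78 °C loss of the β-alkoxide is slow, and the cold quench avoids aromatisation.

Step 7
Reactants: 11 cyclobutanone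
Product: 12 2-cyclobutylidene-1,1-dimethylhydrazine
Conditions: Me2NNH2, MgSO4, Et2O, rt
Reagents that add atoms: N,N-dimethylhydrazine, CN(C)N
Why: Hydrazone formation provides the azaenolate precursor and avoids the self-condensation that plagues direct enolate alkylation of cyclobutanone.

Step 8
Reactants: 12 2-cyclobutylidene-1,1-dimethylhydrazine
Product: 14 2-methylcyclobutan-1-one (racemic), via methylated hydrazone 13 (not isolated)
Conditions: LiN(iPr)2, THF, −78 to 0 °C; MeI, −78 °C; then aq. oxalic acid, Et2O, rt
Reagents that add atoms: iodomethane, CI; water, O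
Why: Hydrazone azaenolate alkylation gives clean mono-methylation and two-phase oxalic acid hydrolysis returns the ketone; the stereocentre formed is racemic and is destroyed in step 9.

Step 9
Reactants: 14 2-methylcyclobutan-1-one
Product: 16 2-methylcyclobut-2-en-1-one, via silyl enol ether 15 (not isolated)
Conditions: Me3SiCl, NaI, Et3N, MeCN, rt; then Pd(OAc)2 (1 equiv), MeCN, rt; product kept in cold solution
Reagents that add atoms: none
Why: Iodotrimethylsilane made in the flask gives the more substituted (thermodynamic) silyl enol ether, and Saegusa–Ito oxidation through the C-bound palladium enolate with β-hydride loss from the ring methylene gives the conjugated cyclobutenone.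

Step 10
Reactants: 16 2-methylcyclobut-2-en-1-one
Product: 17 (S)-2-methylcyclobut-2-en-1-ol
Conditions: (R)-Me-CBS oxazaborolidine (10 mol%), BH3·SMe2, THF, −30 °C
Reagents that add atoms: none
Why: Corey–Bakshi–Shibata reduction; the 2-methylalkenyl arm acts as the large group, so the (R)-catalyst should deliver hydride to give the (S)-carbinol, the future C3, by clean 1,2-reduction.

Step 11
Reactants: 17 (S)-2-methylcyclobut-2-en-1-ol
Product: 18 (S)-tert-butyldimethyl[(2-methylcyclobut-2-en-1-yl)oxy]silane
Conditions: t-BuMe2SiCl, imidazole, CH2Cl2, 0 °C to rt
Reagents that add atoms: tert-butyldimethylsilyl chloride, CC(C)(C)[Si](C)(C)Cl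
Why: Standard silylation of a secondary allylic alcohol; the ether makes the partner less volatile and survives irradiation, thermolysis and strong base.

Step 12
Reactants: 10 methyl 2-[(1R,6S)-6-(4-methoxybenzyloxy)-4-methyl-2-oxocyclohex-3-en-1-yl]acetate; 18 (S)-tert-butyldimethyl[(2-methylcyclobut-2-en-1-yl)oxy]silane
Product: 20 methyl 2-[4-(tert-butyldimethylsilyloxy)-9-(4-methoxybenzyloxy)-1,5-dimethyl-7-oxotricyclo[4.4.0.0(2,5)]decan-8-yl]acetate (cis-anti-cis; 3S,7R,8S), via trans-fused photoadduct 19 (not isolated)
Conditions: hν (350 nm, Pyrex), 18 (3 equiv, excess recovered), CH2Cl2, −40 °C; then basic Al2O3, Et2O, rt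
Reagents that add atoms: none
Why: Light of 350 nm excites only the enone, which crosses to its twisted π,π* triplet. The triplet adds to the strained cyclobutene in two steps through a 1,4-biradical that closes after spin inversion; this is the enone–alkene [2+2] photocycloaddition, in the variant known for 3-methylcyclohexenones with 1-methylcyclobutenes. The one ring closed is the central cyclobutane (C5, C10, C1, C4), formed by recombination of that triplet-derived biradical. The selectivity the step needs is head-to-head regiochemistry (C10 to C1, C5 to C4); it is secured because C10 and C4 both become fully substituted carbons and the other orientation would place them next to each other. C1 and C4 are cis by necessity of the four-membered ring and their sense is set by approach of the enone anti to the C3 silyloxy group; C5 and C10 are set by approach anti to the C8 ether, and any trans-fused ketone 19 is epimerised at C5, α to the carbonyl, on basic alumina to cis-fused 20. The cis ring fusion is the only stereochemical outcome that matters, because it decides alkene geometry in step 13; the four new stereocentres are destroyed there, so facial isomers converge. C3, C7 and C8 are spectators, and C7 stays trans to the C8 ether because that is also its thermodynamic configuration on alumina. The anisyl and ester groups do not absorb at 350 nm, and low temperature with excess alkene suppresses enone dimerisation.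

Step 13
Reactants: 20 cis-anti-cis tricyclic keto ester
Product: 21 methyl 2-[(1R,3Z,5S,7E,10S)-5-(tert-butyldimethylsilyloxy)-10-(4-methoxybenzyloxy)-4,8-dimethyl-2-oxocyclodeca-3,7-dien-1-yl]acetate (germacrane numbering: 1(10)E,4Z; 3S,7R,8S)
Conditions: PhMe (0.01 M, degassed), BHT, base-washed sealed tube, 185 °C
Reagents that add atoms: none
Why: Thermal cycloreversion of the bicyclo[2.2.0]hexane: homolysis of the strained C1–C4 bond gives a cyclohexane-1,4-diyl that fragments at C5–C10, the bond weakened by the adjacent carbonyl and by full substitution at C10. In the chair diyl the cis ring fusion holds one of C6 and C9 axial and the other equatorial, so one alkene forms E and the other Z; the arrangement with the conjugated C4=C5 bond cis and C1=C10 trans is the one known for cis-anti-cis adducts of this type, and C3, C7 and C8 are untouched.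

Step 14
Reactants: 21 cyclodecadienone keto ester
Product: 23 (3S,6R,7R,8S,1(10)E,4Z)-3-(tert-butyldimethylsilyloxy)-8-(4-methoxybenzyloxy)-13-norgermacra-1(10),4-dien-12,6-olide, via hydroxy ester 22 (not isolated)
Conditions: Zn(BH4)2, Et2O, −30 °C; then PPTS (cat.), PhMe, 50 °C
Reagents that add atoms: none
Why: Chelation-controlled 1,2-reduction: zinc bridges the C6 carbonyl and the C8 ether and hydride enters opposite the C7 side chain, giving the 6,8-syn, 6,7-trans alcohol (6R); its hydroxyl then closes the trans-fused γ-lactone on the methyl ester under mild acid.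

Step 15
Reactants: 23 trans-fused lactone
Product: 26 (3S,6R,7R,8S,1(10)E,4Z)-3-(tert-butyldimethylsilyloxy)-8-(4-methoxybenzyloxy)germacra-1(10),4,11(13)-trien-12,6-olide, via Mannich base 24 (not isolated), via ammonium iodide 25 (not isolated)
Conditions: LiN(iPr)2, THF, −78 °C; CH2=NMe2+ I−, −78 to 0 °C; MeI, MeOH, rt; then aq. NaHCO3, EtOAc, rt
Reagents that add atoms: N,N-dimethylmethyleneiminium iodide (Eschenmoser's salt), C=[N+](C)C.[I-]
Why: Aminomethylation of the lactone enolate with Eschenmoser's salt, quaternisation and base-induced elimination is the standard α-methylenation of γ-lactones; C11 ends trigonal, and the lactone α-position is the only enolisable site.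

Step 16
Reactants: 26 methylene lactone
Product: 27 (3S,6R,7R,8S,1(10)E,4Z)-3-(tert-butyldimethylsilyloxy)-8-hydroxygermacra-1(10),4,11(13)-trien-12,6-olide
Conditions: DDQ, CH2Cl2/pH 7 buffer, 0 °C; used at once
Reagents that add atoms: none
Why: Oxidative cleavage of the p-methoxybenzyl ether by DDQ leaves the silyl ether, the alkenes and the methylene lactone alone; the neutral, base-free medium also avoids migration of the lactone to the freed 8-hydroxyl.

Step 17
Reactants: 28 methyl (Z)-2-methylbut-2-enoate (methyl angelate)
Product: 29 (Z)-2-methylbut-2-en-1-ol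
Conditions: iBu2AlH, CH2Cl2, −78 to 0 °C
Reagents that add atoms: none
Why: Hydride reduction of the conjugated ester to the allylic alcohol at low temperature, without isomerising the Z alkene.

Step 18
Reactants: 29 (Z)-2-methylbut-2-en-1-ol
Product: 30 [(2S,3R)-2,3-dimethyloxiran-2-yl]methanol
Conditions: Ti(OiPr)4 (cat.), L-(+)-diisopropyl tartrate, t-BuOOH, 4 Å MS, CH2Cl2, −20 °C
Reagents that add atoms: tert-butyl hydroperoxide, CC(C)(C)OO
Why: Sharpless asymmetric epoxidation; the L-(+)-tartrate catalyst delivers oxygen to the face that gives the 2S centre, and the Z geometry fixes hydroxymethyl and C3-methyl cis on the oxirane.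

Step 19
Reactants: 30 [(2S,3R)-2,3-dimethyloxiran-2-yl]methanol
Product: 31 (2R,3R)-2,3-dimethyloxirane-2-carboxylic acid
Conditions: RuCl3 (cat.), NaIO4, CCl4/MeCN/H2O, rt
Reagents that add atoms: water, O
Why: Ruthenium tetroxide, generated catalytically, oxidises the primary alcohol through the aldehyde hydrate to the acid without opening the epoxide; the C2 descriptor changes from S to R only because carboxyl outranks the ring carbon.

Step 20
Reactants: 27 8S alcohol; 31 (2R,3R)-2,3-dimethyloxirane-2-carboxylic acid
Product: 32 (3S,6R,7R,8R,1(10)E,4Z)-3-(tert-butyldimethylsilyloxy)-8-[(2R,3R)-2,3-dimethyloxirane-2-carbonyloxy]germacra-1(10),4,11(13)-trien-12,6-olide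
Conditions: PPh3, DIAD, PhMe, 0 °C (betaine preformed); 31, then 27, 0 °C to rt
Reagents that add atoms: none
Why: Mitsunobu esterification: the C8 oxyphosphonium ion is displaced by the carboxylate with inversion, turning the 8S alcohol into the 8R ester while attaching the side chain. The acid has no α-hydrogen and is acidic enough to protonate the betaine, and preforming the betaine keeps free phosphine away from the methylene lactone.

Step 21
Reactants: 32 diene ester
Product: 33 (1R,3S,6R,7R,8R,10R,4Z)-3-(tert-butyldimethylsilyloxy)-1,10-epoxy-8-[(2R,3R)-2,3-dimethyloxirane-2-carbonyloxy]germacra-4,11(13)-dien-12,6-olide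
Conditions: mCPBA (1.1 equiv), NaHCO3, CH2Cl2, −20 to 0 °C
Reagents that add atoms: 3-chloroperbenzoic acid, OOC(=O)c1cccc(Cl)c1
Why: Prilezhaev epoxidation of the most electron-rich alkene: C4=C5 is deactivated by two allylic C–O bonds and screened by the silyl ether, and the methylene lactone is electron-poor. The peracid should attack the outer face of the E-alkene, whose inner face is blocked across the ring, to give the trans (1R,10R)-epoxide; the buffer prevents transannular opening.

Step 22
Reactants: 33 silyl ether
Product: 34 (1R,3S,6R,7R,8R,10R,4Z)-1,10-epoxy-3-hydroxy-8-[(2R,3R)-2,3-dimethyloxirane-2-carbonyloxy]germacra-4,11(13)-dien-12,6-olide (CNP0268255.1)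
Conditions: Bu4NF, AcOH (1:1), THF, 0 °C to rt
Reagents that add atoms: none
Why: Fluoride cleaves the silyl ether; buffering with acetic acid keeps the medium near neutral so that neither epoxide opens and the methylene lactone does not take up a nucleophile.

**Compound list**

1 | cis,cis-cyclohexane-1,3,5-triol | O[C@@H]1C[C@H](O)C[C@H](O)C1 | starting material
2 | 4-methoxybenzyl chloride | COc1ccc(CCl)cc1 | starting material
3 | all-cis-5-(4-methoxybenzyloxy)cyclohexane-1,3-diol (meso) | O[C@@H]1C[C@H](O)C[C@H](OCc2ccc(OC)cc2)C1 | intermediate
4 | (1R,3R,5S)-3-hydroxy-5-(4-methoxybenzyloxy)cyclohexyl acetate (all-cis) | O[C@H]1C[C@@H](OC(C)=O)C[C@@H](OCc2ccc(OC)cc2)C1 | intermediate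
5 | (1S,5R)-3-oxo-5-(4-methoxybenzyloxy)cyclohexyl acetate (cis; not isolated) | O=C1C[C@@H](OC(C)=O)C[C@@H](OCc2ccc(OC)cc2)C1 | intermediate
6 | (R)-5-(4-methoxybenzyloxy)cyclohex-2-en-1-one | O=C1C=CC[C@@H](OCc2ccc(OC)cc2)C1 | intermediate
7 | (5R)-1-methyl-5-(4-methoxybenzyloxy)cyclohex-2-en-1-ol (both C1 epimers) | CC1(O)C=CC[C@@H](OCc2ccc(OC)cc2)C1 | intermediate
8 | (S)-3-methyl-5-(4-methoxybenzyloxy)cyclohex-2-en-1-one | CC1=CC(=O)C[C@@H](OCc2ccc(OC)cc2)C1 | intermediate
9 | methyl bromoacetate | COC(=O)CBr | starting material
10 | methyl 2-[(1R,6S)-6-(4-methoxybenzyloxy)-4-methyl-2-oxocyclohex-3-en-1-yl]acetate (side chain trans to the ether; 7R,8S in germacrane numbering) | CC1=CC(=O)[C@H](CC(=O)OC)[C@@H](OCc2ccc(OC)cc2)C1 | intermediate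
11 | cyclobutanone | O=C1CCC1 | starting material
12 | 2-cyclobutylidene-1,1-dimethylhydrazine | CN(C)N=C1CCC1 | intermediate
13 | 1,1-dimethyl-2-(2-methylcyclobutylidene)hydrazine (racemic; not isolated) | CC1CCC1=NN(C)C | intermediate
14 | 2-methylcyclobutan-1-one (racemic) | CC1CCC1=O | intermediate
15 | trimethyl[(2-methylcyclobut-1-en-1-yl)oxy]silane (not isolated) | CC1=C(O[Si](C)(C)C)CC1 | intermediate
16 | 2-methylcyclobut-2-en-1-one | CC1=CCC1=O | intermediate
17 | (S)-2-methylcyclobut-2-en-1-ol | CC1=CC[C@@H]1O | intermediate
18 | (S)-tert-butyldimethyl[(2-methylcyclobut-2-en-1-yl)oxy]silane | CC1=CC[C@@H]1O[Si](C)(C)C(C)(C)C | intermediate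
19 | trans-fused photoadduct, the C5 epimer of 20 (six-membered ring trans-fused to the central cyclobutane; not isolated) | O=C1[C@H](CC(=O)OC)[C@@H](OCc2ccc(OC)cc2)C[C@]2(C)[C@H]3C[C@H](O[Si](C)(C)C(C)(C)C)[C@@]3(C)[C@@H]12 | intermediate
20 | methyl 2-[4-(tert-butyldimethylsilyloxy)-9-(4-methoxybenzyloxy)-1,5-dimethyl-7-oxotricyclo[4.4.0.0(2,5)]decan-8-yl]acetate; cis-anti-cis 6-4-4 tricycle, H5 and the C10 methyl on one face of the central cyclobutane, H1 and the C4 methyl on the other; silyloxy cis to the C4 methyl, benzyloxy cis to the C10 methyl, side chain trans to the benzyloxy group (3S,7R,8S) | O=C1[C@H](CC(=O)OC)[C@@H](OCc2ccc(OC)cc2)C[C@]2(C)[C@H]3C[C@H](O[Si](C)(C)C(C)(C)C)[C@@]3(C)[C@H]12 | intermediate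
21 | methyl 2-[(1R,3Z,5S,7E,10S)-5-(tert-butyldimethylsilyloxy)-10-(4-methoxybenzyloxy)-4,8-dimethyl-2-oxocyclodeca-3,7-dien-1-yl]acetate (1(10)E,4Z; 3S,7R,8S) | O=C1/C=C(/C)[C@@H](O[Si](C)(C)C(C)(C)C)C/C=C(\C)C[C@H](OCc2ccc(OC)cc2)[C@H]1CC(=O)OC | intermediate
22 | methyl 2-[(1S,2R,3Z,5S,7E,10S)-5-(tert-butyldimethylsilyloxy)-2-hydroxy-10-(4-methoxybenzyloxy)-4,8-dimethylcyclodeca-3,7-dien-1-yl]acetate (6R alcohol; not isolated) | O[C@@H]1/C=C(/C)[C@@H](O[Si](C)(C)C(C)(C)C)C/C=C(\C)C[C@H](OCc2ccc(OC)cc2)[C@H]1CC(=O)OC | intermediate
23 | (3S,6R,7R,8S,1(10)E,4Z)-3-(tert-butyldimethylsilyloxy)-8-(4-methoxybenzyloxy)-13-norgermacra-1(10),4-dien-12,6-olide (trans-fused lactone) | C1C(=O)O[C@@H]2/C=C(/C)[C@@H](O[Si](C)(C)C(C)(C)C)C/C=C(\C)C[C@H](OCc3ccc(OC)cc3)[C@@H]12 | intermediate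
24 | 11-(dimethylaminomethyl) derivative of 23 (both C11 epimers; not isolated) | CN(C)CC1C(=O)O[C@@H]2/C=C(/C)[C@@H](O[Si](C)(C)C(C)(C)C)C/C=C(\C)C[C@H](OCc3ccc(OC)cc3)[C@@H]12 | intermediate
25 | 11-(trimethylammoniomethyl) derivative of 23, iodide (not isolated) | C[N+](C)(C)CC1C(=O)O[C@@H]2/C=C(/C)[C@@H](O[Si](C)(C)C(C)(C)C)C/C=C(\C)C[C@H](OCc3ccc(OC)cc3)[C@@H]12.[I-] | intermediate
26 | (3S,6R,7R,8S,1(10)E,4Z)-3-(tert-butyldimethylsilyloxy)-8-(4-methoxybenzyloxy)germacra-1(10),4,11(13)-trien-12,6-olide | C=C1C(=O)O[C@@H]2/C=C(/C)[C@@H](O[Si](C)(C)C(C)(C)C)C/C=C(\C)C[C@H](OCc3ccc(OC)cc3)[C@@H]12 | intermediate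
27 | (3S,6R,7R,8S,1(10)E,4Z)-3-(tert-butyldimethylsilyloxy)-8-hydroxygermacra-1(10),4,11(13)-trien-12,6-olide | C=C1C(=O)O[C@@H]2/C=C(/C)[C@@H](O[Si](C)(C)C(C)(C)C)C/C=C(\C)C[C@H](O)[C@@H]12 | intermediate
28 | methyl (Z)-2-methylbut-2-enoate (methyl angelate) | C/C=C(/C)C(=O)OC | starting material
29 | (Z)-2-methylbut-2-en-1-ol | C/C=C(/C)CO | intermediate
30 | [(2S,3R)-2,3-dimethyloxiran-2-yl]methanol | OC[C@]1(C)O[C@@H]1C | intermediate
31 | (2R,3R)-2,3-dimethyloxirane-2-carboxylic acid | OC(=O)[C@]1(C)O[C@@H]1C | intermediate
32 | (3S,6R,7R,8R,1(10)E,4Z)-3-(tert-butyldimethylsilyloxy)-8-[(2R,3R)-2,3-dimethyloxirane-2-carbonyloxy]germacra-1(10),4,11(13)-trien-12,6-olide | C=C1C(=O)O[C@@H]2/C=C(/C)[C@@H](O[Si](C)(C)C(C)(C)C)C/C=C(\C)C[C@@H](OC(=O)[C@]3(C)O[C@@H]3C)[C@@H]12 | intermediate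
33 | (1R,3S,6R,7R,8R,10R,4Z)-3-(tert-butyldimethylsilyloxy)-1,10-epoxy-8-[(2R,3R)-2,3-dimethyloxirane-2-carbonyloxy]germacra-4,11(13)-dien-12,6-olide | C=C1C(=O)O[C@@H]2/C=C(/C)[C@@H](O[Si](C)(C)C(C)(C)C)C[C@H]3O[C@]3(C)C[C@@H](OC(=O)[C@]3(C)O[C@@H]3C)[C@@H]12 | intermediate
34 | (1R,3S,6R,7R,8R,10R,4Z)-1,10-epoxy-3-hydroxy-8-[(2R,3R)-2,3-dimethyloxirane-2-carbonyloxy]germacra-4,11(13)-dien-12,6-olide | C=C1C(=O)O[C@@H]2/C=C(/C)[C@@H](O)C[C@H]3O[C@]3(C)C[C@@H](OC(=O)[C@]3(C)O[C@@H]3C)[C@@H]12 | target

**Step count and risks**

Total: 22 steps. Longest linear sequence: 14 steps (steps 1–6, 12–16, 20–22). The cyclobutene (steps 7–11) and the acid (steps 17–19) are side branches of five and three steps.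

Step 12 (key step). The likeliest failure is inefficient capture of the short-lived triplet of a β,β-disubstituted enone by a hindered trisubstituted cyclobutene. The α′ side chain and the benzylic ether then offer the excited ketone hydrogen-abstraction channels, and some addition may leak into the head-to-tail sense. The fallback takes the side chain off the chromophore. It sets out from 8 and 18, which are irradiated under the same conditions to give 4-(tert-butyldimethylsilyloxy)-9-(4-methoxybenzyloxy)-1,5-dimethyltricyclo[4.4.0.0(2,5)]decan-7-one F1. The acetate unit is then put on the rigid tricyclic ketone by kinetic deprotonation at the C7 methylene (LiN(iPr)2, −78 °C) and alkylation with 9, with equilibration on alumina to the 7,8-trans epimer. The route is rejoined at 20.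

Step 13. The 1,4-diyl may partition toward scission of C2–C3, and any (E,E)-diene formed from residual trans-fused material would drain by Cope rearrangement; both give a divinylcyclohexanone instead of the ten-membered ring. Part of the material may also emerge with the 4E enone. The fallback sets out from 20 and replaces the long solution thermolysis by flash vacuum pyrolysis with short contact time. The (4E) isomer, methyl 2-[(1R,3E,5S,7E,10S)-5-(tert-butyldimethylsilyloxy)-10-(4-methoxybenzyloxy)-4,8-dimethyl-2-oxocyclodeca-3,7-dien-1-yl]acetate F2, is then isomerised to the cis enone by triplet-sensitised irradiation or catalytic iodine. The route is rejoined at 21.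

Step 9. β-Hydride elimination may run toward the methyl group and give the exocyclic methylene ketone, and the strained enone may polymerise on concentration. The fallback avoids the cyclobutenone and sets out from 11. Addition of MeMgBr gives 1-methylcyclobutan-1-ol F3, and acid-catalysed dehydration with distillation gives 1-methylcyclobutene F4. Allylic oxidation with catalytic SeO2 and t-BuOOH, which goes to the ring methylene at the more substituted alkene carbon, gives racemic 2-methylcyclobut-2-en-1-ol F5. Lipase-catalysed acetylation (Candida antarctica lipase B, vinyl acetate) removes the R enantiomer as its acetate and leaves the S alcohol. The route is rejoined at 17, at the cost of half the material at a cheap stage.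

Step 14. If the ten-membered ring does not allow the C6 carbonyl and the C8 ether to bind one zinc atom, facial selectivity will be poor and a cis-fused lactone will accompany 23; some 1,4-reduction is also possible. The fallback sets out from 21 and replaces substrate control by reagent control. Corey–Bakshi–Shibata reduction with catecholborane is used, with (R)-Me-CBS if the C5 alkenyl arm behaves as the large group, as is usual for enones, and the other enantiomer if not. The same acid-promoted lactonisation follows and the route is rejoined at 23. No new compound is involved.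

Step 20. The α-quaternary glycidate is a sluggish nucleophile, so elimination toward C9 or acyl transfer with retention may compete with displacement, and free phosphine may add to the methylene lactone. The fallback separates inversion from acylation and sets out from 27. Mitsunobu reaction with formic acid, a small acid of similar strength, gives the inverted (8R)-formate, (3S,6R,7R,8R)-3-(tert-butyldimethylsilyloxy)-8-formyloxygermacra-1(10),4,11(13)-trien-12,6-olide F6. Brief treatment with KHCO3 in aqueous methanol frees the (8R)-alcohol F7, in which the 8-hydroxyl is cis to C11 and the 6,12-lactone is therefore the stable form. Yamaguchi esterification with 31 (2,4,6-trichlorobenzoyl chloride, Et3N, DMAP) then proceeds with retention. The route is rejoined at 32.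

Step 21. Facial selectivity rests on the ring conformation alone and may be poor, and some oxidation of C4=C5 cannot be excluded. The fallback sets out from 32 and uses catalyst control: Shi epoxidation with the D-fructose-derived ketone and KHSO5 (as the triple salt 2KHSO5·KHSO4·K2SO4) at buffered pH. This catalyst gives R,R-epoxides from E-trisubstituted alkenes and, being bulky, prefers the unencumbered C1=C10 bond. The route is rejoined at 33. No new compound is involved.

**Further compounds**

F1 | step 12 | 4-(tert-butyldimethylsilyloxy)-9-(4-methoxybenzyloxy)-1,5-dimethyltricyclo[4.4.0.0(2,5)]decan-7-one (cis-anti-cis; 3S,8S) | O=C1C[C@@H](OCc2ccc(OC)cc2)C[C@]2(C)[C@H]3C[C@H](O[Si](C)(C)C(C)(C)C)[C@@]3(C)[C@H]12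
F2 | step 13 | methyl 2-[(1R,3E,5S,7E,10S)-5-(tert-butyldimethylsilyloxy)-10-(4-methoxybenzyloxy)-4,8-dimethyl-2-oxocyclodeca-3,7-dien-1-yl]acetate | O=C1/C=C(\C)[C@@H](O[Si](C)(C)C(C)(C)C)C/C=C(\C)C[C@H](OCc2ccc(OC)cc2)[C@H]1CC(=O)OC
F3 | step 9 | 1-methylcyclobutan-1-ol | CC1(O)CCC1
F4 | step 9 | 1-methylcyclobutene | CC1=CCC1
F5 | step 9 | 2-methylcyclobut-2-en-1-ol (racemic) | CC1=CCC1O
F0 | step 14 | none | none
F6 | step 20 | (3S,6R,7R,8R,1(10)E,4Z)-3-(tert-butyldimethylsilyloxy)-8-formyloxygermacra-1(10),4,11(13)-trien-12,6-olide | C=C1C(=O)O[C@@H]2/C=C(/C)[C@@H](O[Si](C)(C)C(C)(C)C)C/C=C(\C)C[C@@H](OC=O)[C@@H]12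
F7 | step 20 | (3S,6R,7R,8R,1(10)E,4Z)-3-(tert-butyldimethylsilyloxy)-8-hydroxygermacra-1(10),4,11(13)-trien-12,6-olide | C=C1C(=O)O[C@@H]2/C=C(/C)[C@@H](O[Si](C)(C)C(C)(C)C)C/C=C(\C)C[C@@H](O)[C@@H]12
F0 | step 21 | none | none
A1 | alternative 1 | (1(10)E,4Z)-3-hydroxy-8-(triethylsilyloxy)germacra-1(10),4,11(13)-trien-12,6-olide | C=C1C(=O)O[C@@H]2/C=C(/C)[C@@H](O)C/C=C(\C)C[C@@H](O[Si](CC)(CC)CC)[C@@H]12
A2 | alternative 2 | trans-lactone with C11 allyl ester, free C8 hydroxyl, (Z)-alkenyl iodide and silyl-protected primary alcohol | C=CCOC(=O)[C@@H]1C(=O)O[C@H](/C=C(/C)I)[C@H]1[C@H](O)C/C(C)=C/CCO[Si](C)(C)C(C)(C)C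
A3 | alternative 3 | (1(10)E,4Z)-3-(tert-butyldimethylsilyloxy)-8-(4-methoxybenzyloxy)-13-norgermacra-1(10),4-dien-12,6-olide | C1C(=O)O[C@@H]2/C=C(/C)[C@@H](O[Si](C)(C)C(C)(C)C)C/C=C(\C)C[C@@H](OCc3ccc(OC)cc3)[C@@H]12
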